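The readings stem from a simulated flask for substances that don't exist; noise was put on by code.

I was asked how far Qa gets by the end in alder and maple, two flasks that differ in their charge of Qe.

| flask | Qa | Qb | Qe | Qd | remark | time |
|---|---|---|---|---|---|---|
| south-east | 0.10 M | 0.12 M | 0.12 M | 3.8 mM | run made earlier |  |
| west | 0.10 M | 0.080 M | 0.12 M | 7.6 mM | run made earlier |  |
| alder | 0.10 M | 0.0800 M | 0.120 M | 3.8 mM |  | 25 min |
| maple | 0.10 M | 0.0800 M | 0.240 M | 3.8 mM |  | 25 min |

- south-east (time / min: Qa / %, Qf / %): 1.33: 75.1, 23.3; 3.00: 46.6, 51.6; 6.00: 11.3, 87.5; 15.0: 0.5, 99.7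
- west (time / min: Qa / %, Qf / %): 2.00: 36.5, 59.5; 5.00: 18.8, 77.1; 10.0: 18.7, 79.6; 15.0: 19.7, 80.4

(readings scatter by 1 percentage point)

- amounts and yields of Qc count Qm too
- on the list of suspects stand: Qb + Qd <-> Qg; Qg -> Qh; Qh -> Qc + Qj; Qa + Qj -> Qk; Qk -> Qd + Qf; Qa + Qc <-> Qm; Qe + Qc -> Qn
- no earlier run changes the charge of Qe; that part of a forecast is a guess

1. part of the Qa that has reacted at the end, alder
2. part of the Qa that has reacted at the end, maple
3. what raising the concentration of Qe from its lowest to its highest value here does to the part of the Qa that has reacted (changes below 5 percentage points count as none) (no change / it falls / it rises)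

1. West's Qf reached 80.4% at 15.0 min, close to its charged c(Qb)/c(Qa) of 80.0%. The south-east run, with a ratio of 120%, reached 99.7%. I therefore took one Qb per Qa.

2. For alder and maple I reckoned 80.0%, charged Qb over charged Qa, the Qb ceiling, with Qb as limiting reagent.

3. I expected no limit from Qd, because the readings of the south-east run give 26.2 turnovers and alder needs 21.1.

4. I expected no limit from time either. The mean rate of Qf formation read from the south-east run up to 6.00 min was 0.0146 M min⁻¹, and at that rate I reckoned 5.49 min for alder's Qb, less than 25 min. The first interval of the south-east run was faster than that mean by a factor of 1.20, while the margin is a factor of 4.55.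

5. On the list of suspects one Qb gives one Qc, and alder's charge of Qb, 0.0800 M, is less than its charge of Qe, 0.120 M, so I guessed that the larger charge of Qe in maple changes nothing; no earlier run tested this.

The forecast gave 80.5% for alder and 80.5% for maple, each a little above my 80.0%, and no change, holding of west that "Qb runs out rather than the catalyst".

The flasks gave 80.0% for alder, 80.0% for maple and no change.

    Qb + Qd ⇌ Qg (K = 1200 L mol⁻¹, k = 596 L mol⁻¹ min⁻¹)
    Qg → Qh (k = 399 min⁻¹)
    Qh → Qc + Qj (k = 15.7 min⁻¹)
    Qa + Qj → Qk (k = 316 L mol⁻¹ min⁻¹)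
    Qk → Qd + Qf (k = 11.4 min⁻¹)
    Qa + Qc ⇌ Qm, settled at all times (K = 6.30 L mol⁻¹)
    Qe + Qc → Qn (k = 56.6 L mol⁻¹ min⁻¹)

In alder the half-life of Qa by the step from Qa + Qj to Qk was 2.7 min at 2.37 min, short against the 25 min. Qb stood at 0% of its charge by 12.5 min, and Qf at 80.0%, the ceiling of 80.0%. A further flask, alder with 0.25 M of Qa, has a ceiling of 32.0% and gave 32.0%.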